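## The problem

1. Agehoustin F (8) is 5,2'-dihydroxy-6,7,8,4',5'-pentamethoxyflavone. Benzo ring A (C4a, C5–C8, C8a) is fused to the γ-pyrone ring C (O1, C2, C3, C4), and C2 carries aryl ring B (C1'–C6').
2. There is no stereocentre, no stereogenic axis and no acyclic double bond, so nothing has to be set or relayed. The problem is one of substitution pattern and of telling oxygens apart.
3. The hardest element is ring A. It is a hexasubstituted benzene with five contiguous oxygens (O1 on C8a, OMe on C8, C7 and C6, OH on C5) and one carbon (C4 on C4a), a connectivity that no cheap phenol or acetophenone offers.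
4. Of the seven aryl oxygens, five are methyl ethers and two (5-OH, 2'-OH) are free. A route therefore either carries protecting groups and ends with selective dealkylations, or never lets these two oxygens become ethers.
5. Both arenes are very electron-rich (ring B is a hydroquinone monoether, 2'-OH para to 5'-OMe), which rules out late electrophiles and oxidants. Ring C and its 1,3-diketone precursors are opened or cleaved by hot concentrated alkali.
6. A 2'-hydroxyflavone holds one more trap: its open 1,3-diketone form has an ortho OH on both aryl ketone halves and can close to two different chromones.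
7. The enabling feature is the local symmetry of ring A. C5 and C8a, the two carbons ortho to C4a, both carry oxygen, and C6, C7 and C8 between them all carry OMe. C4 plus ring A is thus a 3,4,5-trimethoxybenzoyl group oxygenated at both ortho positions, with a mirror plane through C4, C4a and C7 that is broken only when ring C closes.
8. Its complement, ring B with C2 and C3, is a 2-hydroxy-4,5-dimethoxyacetophenone whose free OH already is the 2'-OH.

## Retrosynthesis

**8 ⇒ 7 ⇒ 6 (cut C5–OH and O1–C8a).** The textbook cuts (O1–C2, C2–C3, C2–C1') all leave ring A as a penta-oxygenated phenol, so they move the difficulty into a building block without solving it. Only a cut of aryl C–O bonds takes oxygen off ring A.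
- The two aryl C–O bonds ortho to C4a are the ones to cut, because they are symmetry-related.
- Replacing the 5-OH of 8 by bromine gives 5-bromoflavone 7. Opening O1–C8a of 7 to a second C–Br gives 1-(2,6-dibromo-3,4,5-trimethoxyphenyl)-3-(2-hydroxy-4,5-dimethoxyphenyl)propane-1,3-dione (6).
- Cutting the C6, C7 or C8 oxygens instead would call for late C–H oxidation next to the more oxidisable ring B.
- 6 has no ring C, only three oxygens on ring A and two identical halogens, and it needs no protecting group.
- The forward reaction must make two C–O bonds at doubly ortho-substituted aryl bromides. One uses the enolate oxygen on C2 and one uses hydroxide, both in the presence of a free phenol.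

**6 ⇒ 3 + 4, through 5 (cut C3–C4).** This cut inverts the usual roles. The ortho-hydroxyacetophenone, 1-(2-hydroxy-4,5-dimethoxyphenyl)ethan-1-one (4), becomes ring B and not ring A. The aroyl partner, 2,6-dibromo-3,4,5-trimethoxybenzoyl chloride (3), becomes ring A and C4.
- The neighbouring cut C2–C3 would need a dibromoacetophenone that is not sold, and a salicylate electrophile that must be protected.
- 4 is commercial, and its OH is carried through unprotected as part of the dilithium enolate-phenoxide 5.
- The forward reaction is C-acylation of 5 by a hindered acid chloride.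

**3 ⇒ 2 ⇒ 1 (cut two C–Br bonds, exchange Cl for OH).** 3 comes from 2,6-dibromo-3,4,5-trimethoxybenzoic acid (2), and 2 from 3,4,5-trimethoxybenzoic acid (1).
- C2 and C6 of 1 are the only free ring positions and both are activated by the methoxy groups, so there is no regiochemical question.
- Bromine is used before the union, so ring B never meets an electrophile.
- None of the three skeletal bonds made in this plan (C3–C4, O1–C8a, C5–O) is made in the textbook route.

## Roads not taken

**Alternative 1:** This is the obvious route, which cuts O1–C2 and C2–C3.
- Forward: Claisen–Schmidt condensation of 2-hydroxy-3,4,5,6-tetramethoxyacetophenone A1 with 2-benzyloxy-4,5-dimethoxybenzaldehyde A2 gives chalcone A3. Iodine-mediated oxidative cyclisation gives flavone A4, and chelation-controlled 5-O-demethylation and hydrogenolysis then give 8. The Baker–Venkataraman variant differs only in oxidation level.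
- Why not: A1 is itself the hexasubstituted, penta-oxygenated benzene and has to be built over several oxidation and methylation steps. Both free OH groups must be masked and unmasked. The key step solves none of the difficulty, and the count is about ten steps against four.

**Alternative 2:** This route cuts C4–C4a, C3–C4 and O1–C2.
- Forward: a three-component carbonylative Sonogashira coupling with 6-endo closure joins 2-iodo-4,5,6-trimethoxybenzene-1,3-diol A5, 1-benzyloxy-2-ethynyl-4,5-dimethoxybenzene A6 and carbon monoxide A7. The product is 2'-O-benzylagehoustin F A8, which is then hydrogenolysed. It uses the same local symmetry, since either OH of A5 may close.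
- Why not: A5 still holds all five oxygens. It needs two aryl C–O bond formations and an iodination on an air-sensitive resorcinol.
- A6 must be protected, because a free ortho-ethynylphenol cyclises to a benzofuran under palladium.
- The key step must beat direct coupling without carbonyl insertion and 5-exo closure to an aurone.
- The count is about nine steps. The chosen plan makes the same two aryl C–O bonds, but lets them also close ring C and set the 5-OH apart.

**Alternative 3:** This route cuts C4a–C5 and C8–C8a, so that ring A is built de novo.
- Forward: the C6-metalated form of 2-(2-benzyloxy-4,5-dimethoxyphenyl)-4H-pyran-4-one A10 adds to dimethyl squarate A9. O-methylation gives racemic cyclobutenone A11, and thermal 4π opening and 6π closure (Moore–Liebeskind ring expansion) gives A8.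
- Appeal: A9 delivers C5–C8 with all four oxygens. The ketene carbonyl becomes the 5-OH and the methylated carbinol becomes the 8-OMe.
- Why not: the plan rests on regioselective metalation of an electrophilic γ-pyrone at C6, against C3, C5 and the ortho positions of ring B, and no secure base exists for that.
- A10 costs about four steps and a protecting group, so the run-up gives away what the key step gains (eight to nine steps).

Key step: step 4

Remark: the target has no stereogenic element. Its SMILES defines one achiral compound, so the demand for a single enantiomer is met trivially.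

## Route

Step 1
Reactants: 1 3,4,5-trimethoxybenzoic acid
Product: 2 2,6-dibromo-3,4,5-trimethoxybenzoic acid
Conditions: Br2 (2.5 equiv), AcOH, 25 → 60 °C, dark
Reagents that add atoms: bromine, BrBr
Why: Electrophilic aromatic bromination; C2 and C6 are the only free positions and each is ortho to one and para to another OMe, so two equivalents can only give 2. It is done before the union so that the more electron-rich ring B never meets bromine.

Step 2
Reactants: 2 2,6-dibromo-3,4,5-trimethoxybenzoic acid
Product: 3 2,6-dibromo-3,4,5-trimethoxybenzoyl chloride
Conditions: SOCl2 (3 equiv), cat. DMF, toluene, 70 °C; evaporate, use crude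
Reagents that add atoms: thionyl chloride, O=S(Cl)Cl
Why: Vilsmeier-catalysed acid chloride formation, which tolerates aryl ethers and bromides. The most reactive acyl donor is chosen because two ortho bromines shield the carbonyl carbon.

Step 3
Reactants: 4 1-(2-hydroxy-4,5-dimethoxyphenyl)ethan-1-one; 3 2,6-dibromo-3,4,5-trimethoxybenzoyl chloride
Product: 6 1-(2,6-dibromo-3,4,5-trimethoxyphenyl)-3-(2-hydroxy-4,5-dimethoxyphenyl)propane-1,3-dione, via dilithium enolate-phenoxide 5 (not isolated)
Conditions: 4, LiHMDS (3.3 equiv), THF, −78 → −10 °C; 3 in THF, −78 °C → rt; 1 M HCl, 0 °C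
Reagents that add atoms: none
Why: Crossed Claisen C-acylation of a ketone enolate, the direct one-flask variant of the Baker–Venkataraman synthesis of ortho-hydroxydibenzoylmethanes; the third equivalent of base deprotonates C3 of the product and stops a second acylation. O-acylation of the phenoxide is no dead end, since excess base carries the ester on by O→C acyl shift, and ring A has no ring hydrogen, so no aryne can form.

Step 4
Reactants: 6 1-(2,6-dibromo-3,4,5-trimethoxyphenyl)-3-(2-hydroxy-4,5-dimethoxyphenyl)propane-1,3-dione
Product: 8 agehoustin F (5-hydroxy-2-(2-hydroxy-4,5-dimethoxyphenyl)-6,7,8-trimethoxy-4H-chromen-4-one), via 5-bromoflavone 7 (not isolated)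
Conditions: Cu(acac)2 (10 mol %), N,N'-bis(4-hydroxy-2,6-dimethylphenyl)oxalamide (10 mol %), LiOH·H2O (6 equiv), degassed DMSO/H2O 4:1 (0.05 M), 80 → 100 °C, Ar; 2 M HCl; then AcOH, cat. H2SO4, 80 °C
Reagents that add atoms: lithium hydroxide, [Li+].[OH-]
Why: The step is a tandem of two known copper-catalysed Ullmann-type C–O couplings. Base turns 6 into its phenoxide/β-diketonate dianion; copper is held near ring A by the oxygen on C4 (the ortho-carbonyl effect of Ullmann chemistry), inserts into one ortho C–Br bond and, after rotation about C3–C4, eliminates reductively with the enolate oxygen on C2, which forms O1–C8a and gives 7. This is the known intramolecular O-arylation of 1-(2-haloaryl)-1,3-diketones to chromones; ring C closes as a six-membered ring by attack of oxygen on an sp2 carbon with an exocyclic leaving group, whereas C-arylation at C3 would need a four-membered ring and attack of the 2'-phenoxide an eight-membered ring. The second bromide, now at C5 and again next to the carbonyl-bearing carbon, is exchanged for hydroxide by the same catalyst (known copper/oxalamide hydroxylation of aryl bromides) and ends as the chelated 5-phenoxide. No regioselectivity is needed, because the two brominated carbons of 6 are related by the local mirror plane through C4, C4a and C7, so either bromide may close the ring and either coupling may come first. The selectivity that is needed is against intermolecular diaryl ether formation, and it is secured by dilution, by the excess of small hydroxide and by the low nucleophilicity of both phenoxides, which are ortho-acylated, chelated and hindered. Opening of ring C by hydroxide at C2–O1 would leave the new C8a–O bond intact and is reversed by the acid finish, where closure onto C2 is favoured over closure of the 2'-OH onto C4, because C4 is flanked by two ortho substituents and tied up in the hydrogen bond to the 5-OH. No stereocentre is formed.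

## Compound list

1 | 3,4,5-trimethoxybenzoic acid | COc1cc(C(=O)O)cc(OC)c1OC | starting material
2 | 2,6-dibromo-3,4,5-trimethoxybenzoic acid | COc1c(Br)c(C(=O)O)c(Br)c(OC)c1OC | intermediate
3 | 2,6-dibromo-3,4,5-trimethoxybenzoyl chloride | COc1c(Br)c(C(=O)Cl)c(Br)c(OC)c1OC | intermediate
4 | 1-(2-hydroxy-4,5-dimethoxyphenyl)ethan-1-one | CC(=O)c1cc(OC)c(OC)cc1O | starting material
5 | dilithium enolate-phenoxide of 4 | [Li+].[Li+].C=C([O-])c1cc(OC)c(OC)cc1[O-] | intermediate
6 | 1-(2,6-dibromo-3,4,5-trimethoxyphenyl)-3-(2-hydroxy-4,5-dimethoxyphenyl)propane-1,3-dione | COc1cc(O)c(C(=O)CC(=O)c2c(Br)c(OC)c(OC)c(OC)c2Br)cc1OC | intermediate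
7 | 5-bromo-2-(2-hydroxy-4,5-dimethoxyphenyl)-6,7,8-trimethoxy-4H-chromen-4-one | COc1cc(O)c(-c2cc(=O)c3c(Br)c(OC)c(OC)c(OC)c3o2)cc1OC | intermediate
8 | agehoustin F, 5-hydroxy-2-(2-hydroxy-4,5-dimethoxyphenyl)-6,7,8-trimethoxy-4H-chromen-4-one (achiral) | COc1cc(O)c(-c2cc(=O)c3c(O)c(OC)c(OC)c(OC)c3o2)cc1OC | target

## Step count and risks

Total steps: 4. Longest linear sequence: 4 (1 → 2 → 3 → 6 → 8). No protecting group is used.

**Step 4 (key step).**
- Risk: both C–Br bonds sit on an electron-rich ring between two ortho substituents, so oxidative addition may be slow. Hydrodebromination, retro-Claisen cleavage of the diketonate by hot hydroxide, intermolecular etherification or air oxidation of the phenoxides could then take over.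
- Fallback: it sets out from 2, uses 5 made from 4 as in step 3, and comes back at 8. The two C–O bonds are made first, on the free acid, where the ortho-carboxylate effect gives the best-precedented copper-mediated exchange of halide for hydroxide.
- Cu2O (cat.) in aqueous NaOH at 100 °C should give 2,6-dihydroxy-3,4,5-trimethoxybenzoic acid F1.
- SOCl2, DMAP and acetone in DME convert it into the salicylate acetonide 5-hydroxy-6,7,8-trimethoxy-2,2-dimethyl-4H-1,3-benzodioxin-4-one F2.
- F2 is opened at its carbonyl by 5 (one extra equivalent of LiHMDS for the free OH) with loss of the acetonide carbon unit. This gives 1-(2,6-dihydroxy-3,4,5-trimethoxyphenyl)-3-(2-hydroxy-4,5-dimethoxyphenyl)propane-1,3-dione F3.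
- AcOH with catalytic H2SO4 at 80 °C closes F3 by dehydration to 8. Ring C is then formed at O1–C2 and no metal has to act on the assembled skeleton.

**Step 3.**
- Risk: the two ortho bromines shield the acyl carbon. Intermolecular C-acylation may be slow, may stop at O-acylation of the phenoxide, or may be outrun by attack of the silazide on the acid chloride.
- Fallback: it sets out from 3 and 4 and comes back at 6. The intermolecular C–C bond formation is replaced by an intramolecular acyl transfer.
- K2CO3 in acetone joins 3 and 4 at oxygen to give 2-acetyl-4,5-dimethoxyphenyl 2,6-dibromo-3,4,5-trimethoxybenzoate F4.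
- KOt-Bu in THF (or KOH in pyridine, 50 °C) then effects the Baker–Venkataraman O→C shift through a six-membered transition state. The hindered carbonyl is there attacked with high effective molarity.

**Step 1.**
- Risk: the second bromination is slowed by the first bromine and by the twisting of the flanked methoxy groups. Forcing it invites ipso attack at C1 with loss of CO2 and ether cleavage by the hydrogen bromide that builds up.
- Fallback: it sets out from 1 and comes back at 2. The carboxyl group is taken out of play.
- Fischer esterification (MeOH, cat. H2SO4) gives methyl 3,4,5-trimethoxybenzoate F5.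
- Bromination (Br2, AcOH) gives methyl 2,6-dibromo-3,4,5-trimethoxybenzoate F6, which cannot decarboxylate.
- The hindered ester is cleaved at the O–methyl bond, not at the acyl carbon (LiI, pyridine, reflux, then acid), to give 2.

## Further compounds

F1 | step 4 | 2,6-dihydroxy-3,4,5-trimethoxybenzoic acid | COc1c(O)c(C(=O)O)c(O)c(OC)c1OC
F2 | step 4 | 5-hydroxy-6,7,8-trimethoxy-2,2-dimethyl-4H-1,3-benzodioxin-4-one | CC1(C)OC(=O)c2c(O)c(OC)c(OC)c(OC)c2O1
F3 | step 4 | 1-(2,6-dihydroxy-3,4,5-trimethoxyphenyl)-3-(2-hydroxy-4,5-dimethoxyphenyl)propane-1,3-dione | COc1cc(O)c(C(=O)CC(=O)c2c(O)c(OC)c(OC)c(OC)c2O)cc1OC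
F4 | step 3 | 2-acetyl-4,5-dimethoxyphenyl 2,6-dibromo-3,4,5-trimethoxybenzoate | CC(=O)c1cc(OC)c(OC)cc1OC(=O)c1c(Br)c(OC)c(OC)c(OC)c1Br
F5 | step 1 | methyl 3,4,5-trimethoxybenzoate | COC(=O)c1cc(OC)c(OC)c(OC)c1
F6 | step 1 | methyl 2,6-dibromo-3,4,5-trimethoxybenzoate | COC(=O)c1c(Br)c(OC)c(OC)c(OC)c1Br
A1 | alternative 1 | 2-hydroxy-3,4,5,6-tetramethoxyacetophenone | CC(=O)c1c(O)c(OC)c(OC)c(OC)c1OC
A2 | alternative 1 | 2-benzyloxy-4,5-dimethoxybenzaldehyde | COc1cc(OCc2ccccc2)c(C=O)cc1OC
A3 | alternative 1 | (E)-3-(2-benzyloxy-4,5-dimethoxyphenyl)-1-(2-hydroxy-3,4,5,6-tetramethoxyphenyl)prop-2-en-1-one | COc1cc(OCc2ccccc2)c(/C=C/C(=O)c2c(O)c(OC)c(OC)c(OC)c2OC)cc1OC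
A4 | alternative 1 | 2-(2-benzyloxy-4,5-dimethoxyphenyl)-5,6,7,8-tetramethoxy-4H-chromen-4-one | COc1cc(OCc2ccccc2)c(-c2cc(=O)c3c(OC)c(OC)c(OC)c(OC)c3o2)cc1OC
A5 | alternative 2 | 2-iodo-4,5,6-trimethoxybenzene-1,3-diol | COc1c(O)c(I)c(O)c(OC)c1OC
A6 | alternative 2 | 1-benzyloxy-2-ethynyl-4,5-dimethoxybenzene | C#Cc1cc(OC)c(OC)cc1OCc1ccccc1
A7 | alternative 2 | carbon monoxide | [C-]#[O+]
A8 | alternative 2 | 2'-O-benzylagehoustin F, 2-(2-benzyloxy-4,5-dimethoxyphenyl)-5-hydroxy-6,7,8-trimethoxy-4H-chromen-4-one | COc1cc(OCc2ccccc2)c(-c2cc(=O)c3c(O)c(OC)c(OC)c(OC)c3o2)cc1OC
A9 | alternative 3 | dimethyl squarate | COC1=C(OC)C(=O)C1=O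
A10 | alternative 3 | 2-(2-benzyloxy-4,5-dimethoxyphenyl)-4H-pyran-4-one | COc1cc(OCc2ccccc2)c(-c2cc(=O)cco2)cc1OC
A11 | alternative 3 | 4-[6-(2-benzyloxy-4,5-dimethoxyphenyl)-4-oxo-4H-pyran-2-yl]-2,3,4-trimethoxycyclobut-2-en-1-one (racemic) | COC1=C(OC)C(OC)(c2cc(=O)cc(-c3cc(OC)c(OC)cc3OCc3ccccc3)o2)C1=O
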